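The data stem from a simulated flask with made-up constants.

Of the J charged to the alpha run, 26.0% is a leftover at 80.0 s: it stands in neither the Q nor the L column, so we book it as J or G. We keep the same ledger for the gamma flask, which has less D and which we must carry from its last reading at 20.0 s to 2.0 min.

| setting | gamma | alpha | flask |
|---|---|---|---|
| J | 0.44 M | 0.44 M | 0.44 M |
| D | 0.23 mM | 0.35 mM | 0.23 mM |
| remark | the very flask that is asked about, followed so far | run made earlier |  |
| time |  |  | 2.0 min |

- gamma (time / s: Q / %, L / %): 10.0: 17, 0; 15.0: 22, 0; 20.0: 28, 0
- alpha (time / s: Q / %, L / %): 10.0: 23, 0; 30.0: 48, 2; 50.0: 62, 3; 80.0: 69, 5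

(standard deviation of a reading: 1.5 percentage points)

* share of Q in Q plus L at 1.0 s
* share of Q in Q plus L at 10 s
* share of Q in Q plus L at 2.0 min

- for Q the Z are counted in
- as a solid, counted per litre of solution: Z
- steps thought possible: D <-> E; Z <-> Q; J <-> G; J + D -> D + Q; D + G -> D + L

The ledger follows J, the limiting reagent, in fractions of its charge. The first entry is J to Q, over D. The next is J to G, with no D in the step. The last is G to L, over D. So D stands in the rates of Q and of L alike and drops out of their ratio, which holds G against J, and G starts from nothing. The ratio of the two rates should therefore start from zero and climb as G builds up. We call L over Q per unit time the drift, and read it in the alpha run where L stands highest: 0.0543 min⁻¹, a reading whose L carries a scatter of 1.5 percentage points. The books close on Q, L and the leftover, and the share asked reads the first two. Carried unchanged to the gamma flask as a straight line from zero, the drift gives us 99.9%, 99.1% and 90.2%.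

The forecast has 99.8%, 98.7% and 92%, lower than ours at 10 s and higher at 2.0 min, holding that G “builds up slowly and uncatalysed from J”.

The flask gives 99.8%, 98.0% and 89.5%.

    D ⇌ E (K = 1.40, k = 0.0110 s⁻¹)
    Z ⇌ Q, rate k2*(cs2 - [Q]) while solid is left; crystals form when [Q] > cs2 (solubility = 0.250 M, k = 0.500 s⁻¹)
    J ⇌ G (K = 0.320, k = 0.00440 s⁻¹)
    J + D → D + Q (k = 77.0 L mol⁻¹ s⁻¹)
    D + G → D + L (k = 76.0 L mol⁻¹ s⁻¹)

At 2.0 min the flask shows a drift of 0.0585 min⁻¹ against our 0.0543 min⁻¹, while at 10 s our share stands 1.1 points above the flask's. The neighbour with 5.8 × 10⁻⁵ M of D gives 98.0% at 10 s, as this flask does. In the flask, the half-life of J by making Q, other concentrations held at their charge, is 0.65 min, shorter than the 2.6 min by its forward loss to G. At 2.00 min, with D at 47.7% of the catalyst charged, J goes to Q at 1.9 times its forward rate to G.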